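**Retrosynthetic overview**
1. The last operations free C15–OH (PMB off) and acylate C8–OH. Before that, the ten-membered carbocycle and the trans γ-lactone come from one C6–C7 disconnection: Cr(II) allylation of a Z-enal by a 2-(bromomethyl)enoate, then lactonisation.
2. The key fragment union is the C3–C4 bond. It is a Pd-catalysed C5–H alkenylation of a 5-unsubstituted 3(2H)-furanone (east half) with a (Z)-alkenyl iodide (west half).
3. East half: the furanone ring comes from a methyl ketone plus a one-carbon amide acetal, C7–C8 from an asymmetric Ni/Cr coupling of an aldehyde with a β-bromoacrylate, and C9–C10 (quaternary C10) from a Cu–box Mukaiyama aldol on biacetyl.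
4. West half: but-2-yne-1,4-diol, with directed trans-hydroalumination/iodination fixing the Z alkene.
5. Ring order: furanone, then ten-membered ring, then γ-lactone.

Atom labels follow germacrane numbering. C1 is the furanone C=O, C3 the furanone C–O, C4=C5 the ring alkene, C6 the lactone CH–O, C8 the CH–O-acyl, C10 the quaternary carbon, C11–C13 the methylene lactone and C15 the CH2OH. L* is (S)-N-[2-(4-isopropyl-4,5-dihydrooxazol-2-yl)-6-methylphenyl]methanesulfonamide, a Kishi-type ligand.

Assumption: the antipodes of the chiral ligands [(R,R)-t-Bu-box, (S)-L*] are assigned by analogy with their usual sense of induction; if a first run shows the opposite sense, the mirror-image ligand is used and nothing else changes.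

**Step 1**
Reactants: 1 methyl 2-(hydroxymethyl)acrylate
Product: 2 methyl 2-[(tert-butyldimethylsilyloxy)methyl]acrylate
Conditions: TBSCl, imidazole, CH2Cl2, 0 °C to rt
Reagents that add atoms: tert-butyldimethylsilyl chloride, CC(C)(C)[Si](C)(C)Cl
Why: Corey-type silylation of the primary allylic alcohol masks C13–OH through the halogenation, Cr and Pd steps; no stereocentre is formed.

**Step 2**
Reactants: 2 methyl 2-[(tert-butyldimethylsilyloxy)methyl]acrylate
Product: 3 methyl 2,3-dibromo-2-[(tert-butyldimethylsilyloxy)methyl]propanoate (racemic)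
Conditions: Br2, CH2Cl2, 0 °C to rt, dark
Reagents that add atoms: bromine, BrBr
Why: Electrophilic bromine addition to the 1,1-disubstituted acrylate; the new stereocentre is racemic and is erased in step 3.

**Step 3**
Reactants: 3 methyl 2,3-dibromo-2-[(tert-butyldimethylsilyloxy)methyl]propanoate
Product: 4 methyl (E)-3-bromo-2-[(tert-butyldimethylsilyloxy)methyl]acrylate (Br trans to CO2Me)
Conditions: DBU (1.1 equiv), Et2O, 0 °C to rt
Reagents that add atoms: none
Why: E2 dehydrobromination: with no α-H, only the acidified CH2Br proton can leave with the tertiary bromide, and as with methacrylate dibromides the E bromide predominates, the minor Z isomer being removed by chromatography.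

**Step 4**
Reactants: 5 but-2-yne-1,4-diol
Product: 6 4-(4-methoxybenzyloxy)but-2-yn-1-ol
Conditions: NaH (1 equiv), PMBCl (1 equiv), TBAI (cat.), 5 (3 equiv), THF–DMF, 0 °C to rt
Reagents that add atoms: 4-methoxybenzyl chloride, COc1ccc(CCl)cc1
Why: Williamson etherification; the excess of symmetrical diol gives the monoether, which leaves one free OH to direct step 5.

**Step 5**
Reactants: 6 4-(4-methoxybenzyloxy)but-2-yn-1-ol
Product: 8 (Z)-3-iodo-4-(4-methoxybenzyloxy)but-2-en-1-ol, via cyclic alkenylalanate 7 (not isolated)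
Conditions: Red-Al, THF, 0 °C to rt; then I2, THF, −78 °C
Reagents that add atoms: iodine, II (Red-Al, [Na+].[AlH2-](OCCOC)OCCOC, puts atoms other than H only into 7)
Why: Hydroxyl-directed trans-hydroalumination of the propargylic alcohol puts Al on the distal alkyne carbon in a five-membered alanate, and iodinolysis with retention gives only the Z iodide, which fixes the C4=C5 geometry (I, later the furanone, cis to C6).

**Step 6**
Reactants: 8 (Z)-3-iodo-4-(4-methoxybenzyloxy)but-2-en-1-ol
Product: 9 (Z)-3-iodo-4-(4-methoxybenzyloxy)but-2-enal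
Conditions: MnO2, CH2Cl2, rt
Reagents that add atoms: none
Why: MnO2 allylic oxidation is neutral, so the C–I bond, the PMB ether and the Z geometry survive.

**Step 7**
Reactants: 9 (Z)-3-iodo-4-(4-methoxybenzyloxy)but-2-enal
Product: 10 (Z)-2-iodo-4,4-dimethoxy-1-(4-methoxybenzyloxy)but-2-ene
Conditions: HC(OMe)3, PPTS (cat.), MeOH, rt
Reagents that add atoms: trimethyl orthoformate, COC(OC)OC
Why: Acid-catalysed acetalisation with orthoformate as water scavenger masks C6 at the aldehyde level for the Pd step, so it can later be released without an oxidation.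

**Step 8**
Reactants: 11 S-ethyl thioacetate
Product: 13 1-(ethylthio)-1-(trimethylsilyloxy)ethene, via lithium thioester enolate 12 (not isolated)
Conditions: LDA, THF, −78 °C; then TMSCl
Reagents that add atoms: trimethylsilyl chloride, C[Si](C)(C)Cl (LDA, [Li+].CC(C)[N-]C(C)C, puts Li only into 12)
Why: Kinetic enolisation and O-silylation of the thioester give the silyl ketene thioacetal needed for the Mukaiyama aldol.

**Step 9**
Reactants: 13 1-(ethylthio)-1-(trimethylsilyloxy)ethene; 14 butane-2,3-dione
Product: 15 S-ethyl (R)-3-methyl-4-oxo-3-(trimethylsilyloxy)pentanethioate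
Conditions: [Cu((R,R)-t-Bu-box)](OTf)2 (10 mol %), 14 (3 equiv), THF, −78 °C; neutral work-up
Reagents that add atoms: none
Why: Evans Cu(II)–bis(oxazoline) Mukaiyama aldol: the 1,2-diketone chelates square-planar Cu(II) and the t-Bu groups leave one carbonyl face open, which sets C10 as R; silyl transfer keeps the adduct as its TMS ether (no retro-aldol) and excess diketone prevents double addition.

**Step 10**
Reactants: 15 S-ethyl (R)-3-methyl-4-oxo-3-(trimethylsilyloxy)pentanethioate
Product: 16 (R)-3-methyl-4-oxo-3-(trimethylsilyloxy)pentanal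
Conditions: Et3SiH, 10% Pd/C (5 mol %), acetone, rt
Reagents that add atoms: none
Why: Fukuyama reduction turns only the thioester into the aldehyde under neutral conditions; the ketone, the TMS ether and C10 are untouched and no alkene is present yet.

**Step 11**
Reactants: 16 (R)-3-methyl-4-oxo-3-(trimethylsilyloxy)pentanal; 4 methyl (E)-3-bromo-2-[(tert-butyldimethylsilyloxy)methyl]acrylate
Product: 17 methyl (2E,4R,6R)-2-[(tert-butyldimethylsilyloxy)methyl]-4-hydroxy-6-methyl-7-oxo-6-(trimethylsilyloxy)oct-2-enoate
Conditions: CrCl2 (4 equiv), (S)-L* (4.4 equiv), Et3N (4.4 equiv), NiCl2 (2 mol %), THF, rt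
Reagents that add atoms: none
Why: Asymmetric Nozaki–Hiyama–Kishi Ni/Cr alkenylation is selective for the aldehyde over the ketone and keeps the alkene geometry (ester trans to the new carbinol, so no butenolide forms), and the sulfonamide ligand directs Si-face attack to set C8 as R.

**Step 12**
Reactants: 17 the allylic alcohol from step 11
Product: 18 methyl (2E,4R,6R)-4-(tert-butyldimethylsilyloxy)-2-[(tert-butyldimethylsilyloxy)methyl]-6-methyl-7-oxo-6-(trimethylsilyloxy)oct-2-enoate
Conditions: TBSCl, imidazole, DMAP (cat.), DMF, rt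
Reagents that add atoms: tert-butyldimethylsilyl chloride, CC(C)(C)[Si](C)(C)Cl
Why: Silyl ether protection with retention at C8; a silyloxy group is inert to Pd(0) and a poor leaving group in the later allylchromium species, unlike an allylic ester.

**Step 13**
Reactants: 18 the bis-TBS TMS methyl ketone from step 12
Product: 20 methyl (2E,4R)-4-(tert-butyldimethylsilyloxy)-2-[(tert-butyldimethylsilyloxy)methyl]-5-[(2R)-2-methyl-3-oxo-2,3-dihydrofuran-2-yl]pent-2-enoate, via enaminone 19 (not isolated)
Conditions: Me2NCH(OMe)2, PhMe, 100 °C; concentrate; then 1 M aq. citric acid, THF, 40 °C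
Reagents that add atoms: N,N-dimethylformamide dimethyl acetal, COC(OC)N(C)C
Why: Amide-acetal condensation can occur only at the single enolisable CH3 (C2) and brings in C3; mild acid then removes the tertiary TMS group and the C10–OH closes the 3(2H)-furanone by oxa-Michael addition–elimination of Me2NH, with both TBS ethers and C8/C10 unchanged.

**Step 14**
Reactants: 20 the 5-unsubstituted furanone from step 13; 10 (Z)-2-iodo-4,4-dimethoxy-1-(4-methoxybenzyloxy)but-2-ene
Product: 21 methyl (2E,4R)-4-(tert-butyldimethylsilyloxy)-2-[(tert-butyldimethylsilyloxy)methyl]-5-{(2R)-5-[(2Z)-4,4-dimethoxy-1-(4-methoxybenzyloxy)but-2-en-2-yl]-2-methyl-3-oxo-2,3-dihydrofuran-2-yl}pent-2-enoate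
Conditions: Pd(OAc)2 (10 mol %), PCy3·HBF4 (20 mol %), PivOH (30 mol %), Ag2CO3 (1.0 equiv), 1,4-dioxane, 70 °C
Reagents that add atoms: none
Why: Proposed new method: Pd-catalysed C5–H alkenylation of a 5-unsubstituted 3(2H)-furanone with an alkenyl iodide; oxidative addition of 10 keeps the Z geometry, Ag2CO3 removes iodide to give a cationic alkenyl–Pd(II) pivalate, and the C3–C4 bond forms at furanone C5 either by concerted metalation–deprotonation of the most acidic sp2 C–H (α to the ring O, β to C=O) followed by reductive elimination, or by Heck-type insertion in which both the enol-ether and the enone polarisation put carbon on C5 and Pd on C4, the O-bound Pd enolate letting Pd change face for syn β-H elimination, so both paths give 21; the closest known reaction types are Pd-catalysed C2–H arylation/alkenylation of chromones and 4-pyranones, Heck reactions of cyclic enones and direct alkenylation of furans and azoles with alkenyl halides; no stereocentre is formed, the silyl ethers and acetal are not ionised by Pd(0), and the hindered trisubstituted enoate is a far poorer insertion partner.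

**Step 15**
Reactants: 21 the coupled acetal from step 14
Product: 22 methyl (2E,4R)-4-(tert-butyldimethylsilyloxy)-2-(hydroxymethyl)-5-{(2R)-5-[(2Z)-1-(4-methoxybenzyloxy)-4-oxobut-2-en-2-yl]-2-methyl-3-oxo-2,3-dihydrofuran-2-yl}pent-2-enoate
Conditions: AcOH–THF–H2O (3:1:1), 40 °C
Reagents that add atoms: water, O
Why: Mild acid hydrolysis cleaves the primary allylic TBS ether and the dimethyl acetal in one operation, while the hindered secondary TBS ether, the PMB ether and the vinylogous ester survive.

**Step 16**
Reactants: 22 the hydroxy enal from step 15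
Product: 24 methyl (2Z,4R)-2-(bromomethyl)-4-(tert-butyldimethylsilyloxy)-5-{(2R)-5-[(2Z)-1-(4-methoxybenzyloxy)-4-oxobut-2-en-2-yl]-2-methyl-3-oxo-2,3-dihydrofuran-2-yl}pent-2-enoate, via allylic mesylate 23 (not isolated)
Conditions: MsCl, Et3N, CH2Cl2, −20 °C; then LiBr, THF, 0 °C
Reagents that add atoms: lithium bromide, [Li+].[Br-] (methanesulfonyl chloride, CS(=O)(=O)Cl, puts atoms only into 23)
Why: Mesylation followed by SN2 bromide displacement converts the primary allylic alcohol without touching the enal, which phosphine/CBr4 conditions would attack.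

**Step 17**
Reactants: 24 the bromo enal from step 16
Product: 26 8-O-TBS 15-O-PMB macrolactone (ten-membered ring and 6,7-trans α-methylene-γ-lactone closed; C6 C7 C8 C10 arranged as in the target), via macrocyclic hydroxy ester 25 (not isolated)
Conditions: CrCl2 (8 equiv), (S)-L* (8.8 equiv), Et3N (8.8 equiv), THF, rt, 24 added by syringe pump (final 2 mM); aqueous work-up; then PPTS (cat.), PhH, 50 °C
Reagents that add atoms: none
Why: Intramolecular Nozaki–Hiyama (Cr(II) Barbier) allylation: the allylchromium(III) equilibrates to its E form and adds through C7 to the tethered enal in a chair Zimmerman–Traxler transition state, giving the 6,7-anti adduct (the trans-lactone), the ligand directs Si-face attack on the aldehyde (6R and hence C7 as drawn), the C8 silyloxy group in an inside-alkoxy orientation supports the same face, the bulky Cr(III) allyl prefers the aldehyde to the vinylogous-ester C=O, and mild acid then closes the lactone on the only free hydroxyl.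

**Step 18**
Reactants: 26 8-O-TBS 15-O-PMB macrolactone
Product: 27 8-hydroxy 15-O-PMB macrolactone (6R,7R,8R,10R)
Conditions: HF·pyridine, pyridine, THF, 0 °C to rt
Reagents that add atoms: none
Why: Fluoride-mediated desilylation under buffered, non-basic conditions frees C8–OH without opening or migrating the lactone; the PMB ether is orthogonal.

**Step 19**
Reactants: 27 8-hydroxy 15-O-PMB macrolactone
Product: 28 15-O-PMB ether of the target (8-O-isobutyrate; 6R,7R,8R,10R)
Conditions: i-PrCOCl, pyridine, DMAP (cat.), CH2Cl2, 0 °C to rt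
Reagents that add atoms: isobutyryl chloride, CC(C)C(=O)Cl
Why: DMAP-catalysed acylation of the only free hydroxyl proceeds at oxygen, so C8 keeps its configuration.

**Step 20**
Reactants: 28 15-O-PMB ether of the target
Product: 29 target CNP0176924.3 (6R,7R,8R,10R; 4Z)
Conditions: DDQ (1.3 equiv), CH2Cl2–pH 7 buffer, 0 °C
Reagents that add atoms: none
Why: Oxidative PMB cleavage (hydride abstraction by DDQ, then hydrolysis) is neutral and spares the electron-poor dienone, the methylene lactone and the ester.

**Compound list**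
1 | methyl 2-(hydroxymethyl)acrylate | C=C(CO)C(=O)OC | starting material
2 | methyl 2-[(tert-butyldimethylsilyloxy)methyl]acrylate | C=C(CO[Si](C)(C)C(C)(C)C)C(=O)OC | intermediate
3 | methyl 2,3-dibromo-2-[(tert-butyldimethylsilyloxy)methyl]propanoate (racemic) | COC(=O)C(Br)(CBr)CO[Si](C)(C)C(C)(C)C | intermediate
4 | methyl (E)-3-bromo-2-[(tert-butyldimethylsilyloxy)methyl]acrylate | COC(=O)/C(CO[Si](C)(C)C(C)(C)C)=C/Br | intermediate
5 | but-2-yne-1,4-diol | OCC#CCO | starting material
6 | 4-(4-methoxybenzyloxy)but-2-yn-1-ol | OCC#CCOCc1ccc(OC)cc1 | intermediate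
7 | cyclic alkenylalanate, sodium salt (five-membered O–Al–C ring, two 2-methoxyethoxy groups on Al) | [Na+].COCCO[Al-]1(OCCOC)OCC=C1COCc2ccc(OC)cc2 | intermediate
8 | (Z)-3-iodo-4-(4-methoxybenzyloxy)but-2-en-1-ol | OC/C=C(\I)COCc1ccc(OC)cc1 | intermediate
9 | (Z)-3-iodo-4-(4-methoxybenzyloxy)but-2-enal | O=C/C=C(\I)COCc1ccc(OC)cc1 | intermediate
10 | (Z)-2-iodo-4,4-dimethoxy-1-(4-methoxybenzyloxy)but-2-ene | COC(OC)/C=C(\I)COCc1ccc(OC)cc1 | intermediate
11 | S-ethyl thioacetate | CC(=O)SCC | starting material
12 | lithium enolate of S-ethyl thioacetate | [Li+].C=C([O-])SCC | intermediate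
13 | 1-(ethylthio)-1-(trimethylsilyloxy)ethene | C=C(O[Si](C)(C)C)SCC | intermediate
14 | butane-2,3-dione | CC(=O)C(C)=O | starting material
15 | S-ethyl (R)-3-methyl-4-oxo-3-(trimethylsilyloxy)pentanethioate | CCSC(=O)C[C@@](C)(O[Si](C)(C)C)C(C)=O | intermediate
16 | (R)-3-methyl-4-oxo-3-(trimethylsilyloxy)pentanal | O=CC[C@@](C)(O[Si](C)(C)C)C(C)=O | intermediate
17 | methyl (2E,4R,6R)-2-[(TBS-oxy)methyl]-4-hydroxy-6-methyl-7-oxo-6-(TMS-oxy)oct-2-enoate | COC(=O)/C(CO[Si](C)(C)C(C)(C)C)=C/[C@H](O)C[C@@](C)(O[Si](C)(C)C)C(C)=O | intermediate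
18 | 4-O-TBS ether of 17 | COC(=O)/C(CO[Si](C)(C)C(C)(C)C)=C/[C@H](O[Si](C)(C)C(C)(C)C)C[C@@](C)(O[Si](C)(C)C)C(C)=O | intermediate
19 | (E)-β-dimethylamino enone (enaminone) from 18 | COC(=O)/C(CO[Si](C)(C)C(C)(C)C)=C/[C@H](O[Si](C)(C)C(C)(C)C)C[C@@](C)(O[Si](C)(C)C)C(=O)/C=C/N(C)C | intermediate
20 | east half, 5-unsubstituted (2R)-2-methyl-3(2H)-furanone with the (4R)-bis-TBS enoate side chain | COC(=O)/C(CO[Si](C)(C)C(C)(C)C)=C/[C@H](O[Si](C)(C)C(C)(C)C)C[C@@]1(C)OC=CC1=O | intermediate
21 | coupled 5-[(Z)-alkenyl]furanone dimethyl acetal | COC(=O)/C(CO[Si](C)(C)C(C)(C)C)=C/[C@H](O[Si](C)(C)C(C)(C)C)C[C@@]1(C)OC(=CC1=O)/C(COCc2ccc(OC)cc2)=C\C(OC)OC | intermediate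
22 | hydroxy (Z)-enal | COC(=O)/C(CO)=C/[C@H](O[Si](C)(C)C(C)(C)C)C[C@@]1(C)OC(=CC1=O)/C(COCc2ccc(OC)cc2)=C\C=O | intermediate
23 | allylic mesylate of 22 | COC(=O)/C(COS(C)(=O)=O)=C/[C@H](O[Si](C)(C)C(C)(C)C)C[C@@]1(C)OC(=CC1=O)/C(COCc2ccc(OC)cc2)=C\C=O | intermediate
24 | (Z)-2-(bromomethyl)enoate (Z)-enal | COC(=O)/C(CBr)=C/[C@H](O[Si](C)(C)C(C)(C)C)C[C@@]1(C)OC(=CC1=O)/C(COCc2ccc(OC)cc2)=C\C=O | intermediate
25 | macrocyclic hydroxy ester (6-OH, 8-OTBS, 15-OPMB, C12 methyl ester; CIP 6R,7S,8R,10R, same spatial arrangement as the target) | COC(=O)C(=C)[C@H]1[C@H](O)/C=C(/COCc3ccc(OC)cc3)C2=CC(=O)[C@@](C)(C[C@H]1O[Si](C)(C)C(C)(C)C)O2 | intermediate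
26 | 8-O-TBS 15-O-PMB macrolactone (CIP 6R,7S,8R,10R, same spatial arrangement as the target) | C=C1C(=O)O[C@@H]2/C=C(/COCc4ccc(OC)cc4)C3=CC(=O)[C@@](C)(C[C@@H](O[Si](C)(C)C(C)(C)C)[C@@H]12)O3 | intermediate
27 | 8-hydroxy 15-O-PMB macrolactone (6R,7R,8R,10R) | C=C1C(=O)O[C@@H]2/C=C(/COCc4ccc(OC)cc4)C3=CC(=O)[C@@](C)(C[C@@H](O)[C@@H]12)O3 | intermediate
28 | 15-O-PMB ether of the target (6R,7R,8R,10R) | C=C1C(=O)O[C@@H]2/C=C(/COCc4ccc(OC)cc4)C3=CC(=O)[C@@](C)(C[C@@H](OC(=O)C(C)C)[C@@H]12)O3 | intermediate
29 | CNP0176924.3 (8-O-isobutyryl furanoheliangolide; 6R,7R,8R,10R, 4Z) | C=C1C(=O)O[C@@H]2/C=C(/CO)C3=CC(=O)[C@@](C)(C[C@@H](OC(=O)C(C)C)[C@@H]12)O3 | target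

**Totals and risks**

Total step count: 20.

Longest linear sequence: 13 steps (8–20). The branch 1–3 followed by 11–20 is equally long, and the west branch 4–7 followed by 14–20 is 11 steps.

**Most likely to fail, first: step 14, the new C5–H alkenylation.**
- What can go wrong: substitution at C4, reductive Heck product, homocoupling of 10, or no turnover.
- The fallback uses known chemistry (conjugate addition to a 3(2H)-furanone, then Saegusa–Ito oxidation). It sets out from 10 and 20 and comes back at 21.
- Iodine–magnesium exchange on 10 with i-PrMgCl·LiCl in THF at −40 °C gives, with retention, the (Z)-alkenylmagnesium chloride F1.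
- F1 is added to 20 at −78 °C with CuI·2LiCl (20 mol %) and TMSCl. The unsubstituted β-carbon of the furanone reacts much faster than the trisubstituted enoate.
- This gives the trimethylsilyl enol ether adduct F2, a mixture at the new C3 centre, which does not matter.
- Pd(OAc)2 in MeCN at rt then restores the C2=C3 double bond and delivers 21.

**Second: step 17, the macrocyclisation.**
- What can go wrong: oligomers, reductive 1,4-loss of the C8 silyloxy group to a diene, attack of C7 on the furanone C=O (a five-membered ring), or the wrong face.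
- The fallback changes how the nucleophile is made, from reduction of a bromide to π-allylpalladium umpolung of a carbonate. It sets out from 22 and comes back at 26.
- Methyl chloroformate and pyridine in CH2Cl2 at 0 °C convert 22 into the allylic methyl carbonate F3.
- Slow addition of F3 to Pd(PPh3)4 (10 mol %) and InI (2 equiv) in THF (2 mM) forms the allylindium(III) species only as fast as Pd turns over.
- That species is aldehyde-selective and anti-selective through a closed transition state. It gives hydroxy ester 25, which PPTS in benzene closes to 26.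

**Third: step 11, the asymmetric Ni/Cr coupling.**
- What can go wrong: modest control at C8, sluggish bromide, or loss of alkene geometry with butenolide formation.
- The fallback forms C7–C8 at the acyl level and sets C8 by reagent-controlled ketone reduction. It sets out from 4 and 15 and comes back at 17.
- Compound 4 with (Bu3Sn)2 and Pd(PPh3)4 in toluene at 100 °C gives the (E)-alkenylstannane F4.
- Neutral thioester–stannane coupling of F4 with 15 (Pd2(dba)3, tri-2-furylphosphine, copper(I) diphenylphosphinate, THF, 40 °C) gives the γ-oxo enoate F5.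
- (R)-BINAL-H in THF at −100 to −78 °C reduces the conjugated ketone much faster than the hindered dialkyl ketone and gives the 4R alcohol 17.

**Further compounds**
F1 | step 14 | (Z)-[4,4-dimethoxy-1-(4-methoxybenzyloxy)but-2-en-2-yl]magnesium chloride | Cl[Mg]/C(COCc1ccc(OC)cc1)=C\C(OC)OC
F2 | step 14 | trimethylsilyl enol ether of the conjugate adduct (3-TMS-oxy-2,5-dihydrofuran, epimers at C3) | COC(=O)/C(CO[Si](C)(C)C(C)(C)C)=C/[C@H](O[Si](C)(C)C(C)(C)C)C[C@@]1(C)OC(C=C1O[Si](C)(C)C)/C(COCc2ccc(OC)cc2)=C\C(OC)OC
F3 | step 17 | allylic methyl carbonate of 22 | COC(=O)/C(COC(=O)OC)=C/[C@H](O[Si](C)(C)C(C)(C)C)C[C@@]1(C)OC(=CC1=O)/C(COCc2ccc(OC)cc2)=C\C=O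
F4 | step 11 | methyl (E)-2-[(tert-butyldimethylsilyloxy)methyl]-3-(tributylstannyl)acrylate (Sn trans to CO2Me) | COC(=O)/C(CO[Si](C)(C)C(C)(C)C)=C/[Sn](CCCC)(CCCC)CCCC
F5 | step 11 | methyl (2E,6R)-2-[(tert-butyldimethylsilyloxy)methyl]-6-methyl-4,7-dioxo-6-(trimethylsilyloxy)oct-2-enoate | COC(=O)/C(CO[Si](C)(C)C(C)(C)C)=C/C(=O)C[C@@](C)(O[Si](C)(C)C)C(C)=O
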